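**Retrosynthetic overview**

1. Endgame: the C19 acid comes from the C19 carbinol after selective acetylation of the C15 hydroxyl of a 15,19-diol; one LiAlH4 reduction of a C15/C19 diester gives that diol and frees the chiral auxiliary.
2. Side chain: the 13E alkene comes from a stereoretentive Me2CuLi substitution of a (Z)-enol phosphate of a β-keto ester, made by a Blaise reaction on a C13 nitrile; the C3 oxygen is removed by Barton–McCombie deoxygenation.
3. Key disconnection: C4–C5 and C9–C10 are formed in one Mn(OAc)3/Cu(OAc)2 oxidative radical cascade of an acyclic (E,E)-diene 2-methyl-3-oxo ester; ring A closes first, ring B second, then the C8=C17 exocyclic alkene is released.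
4. Enabling feature: C4 of ring A carries both C18 (CH3) and C19 (carboxyl) and is bonded to C3, so a 3-oxo derivative makes C4 the α-carbon of a 2-methylacetoacetate, the site of an electrophilic tertiary radical. C5=C10 and C9=C8 are the head-to-tail trisubstituted alkenes of an isoprenoid chain, each five atoms from the radical that attacks it, and C8 keeps a methyl (C17) that becomes the exocyclic methylene.
5. Acyclic precursor: γ-alkylation of the dianion of (−)-8-phenylmenthyl 2-methylacetoacetate with an ω-bromo dienenitrile made from geranyl bromide, acetonitrile and an SeO2 oxidation; a nitrile stub is used instead of the finished side chain so that no third alkene can extend the cascade.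

Key step: step 6

Notation: labdane numbering (ring A = C1–C5, C10; ring B = C5–C10; C17 = exocyclic CH2 on C8; C18/C19 = CH3/carboxyl on C4; C20 = CH3 on C10; C11–C16 = side chain on C9); Pm = (1R,2S,5R)-5-methyl-2-(2-phenylpropan-2-yl)cyclohexyl, the (−)-8-phenylmenthyl group.

Assumption: the (1R,2S,5R)-auxiliary is taken to expose the face of the C4 radical that leads to the 5α-H, 10β-methyl series, by analogy with related auxiliary-controlled oxidative cyclizations of 2-alkylacetoacetates; if the sense proved opposite, the enantiomeric auxiliary would be used with no other change.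

**Route**

Step 1
Reactants: 1 geranyl bromide
Product: 2 (4E)-5,9-dimethyldeca-4,8-dienenitrile
Conditions: MeCN (5 equiv), n-BuLi (4.5 equiv), THF, −78 °C; then 1, −78 to −40 °C
Reagents that add atoms: acetonitrile (CC#N)
Why: SN2 alkylation of lithioacetonitrile (formed in the flask from acetonitrile) at the primary allylic bromide keeps the E alkene (excess anion suppresses dialkylation) and installs C12 and C13 as a nitrile stub that tolerates radicals and oxidants.

Step 2
Reactants: 2 (4E)-5,9-dimethyldeca-4,8-dienenitrile
Product: 3 (4E,8E)-10-hydroxy-5,9-dimethyldeca-4,8-dienenitrile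
Conditions: SeO2 (cat.), t-BuOOH, salicylic acid (cat.), CH2Cl2, 0 °C to rt
Reagents that add atoms: selenium dioxide (O=[Se]=O); tert-butyl hydroperoxide (CC(C)(C)OO)
Why: SeO2 allylic oxidation (ene reaction then [2,3]-sigmatropic shift), in which catalytic SeO2 delivers the oxygen and t-BuOOH restores it, should attack the E-methyl of the terminal, least hindered trisubstituted alkene and give the (E)-allylic alcohol whose carbinol carbon becomes C1.

Step 3
Reactants: 3 (4E,8E)-10-hydroxy-5,9-dimethyldeca-4,8-dienenitrile
Product: 4 (4E,8E)-10-bromo-5,9-dimethyldeca-4,8-dienenitrile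
Conditions: CBr4, PPh3, CH2Cl2, 0 °C
Reagents that add atoms: tetrabromomethane (BrC(Br)(Br)Br)
Why: the Appel reaction converts the primary allylic alcohol into the bromide under neutral conditions without allylic transposition, and the nitrile is inert.

Step 4
Reactants: 5 (−)-8-phenylmenthol; 6 ethyl 2-methyl-3-oxobutanoate
Product: 7 Pm 2-methyl-3-oxobutanoate
Conditions: DMAP (cat.), toluene, reflux, EtOH removed (4 Å sieves)
Reagents that add atoms: none
Why: DMAP-catalysed transesterification of a β-keto ester, driven by removal of ethanol, loads the chiral auxiliary; the epimeric α-centre is destroyed later.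

Step 5
Reactants: 7 Pm 2-methyl-3-oxobutanoate; 4 (4E,8E)-10-bromo-5,9-dimethyldeca-4,8-dienenitrile
Product: 9 acyclic cyano keto ester, via dilithium dianion 8 (not isolated)
Conditions: LDA (2.05 equiv), THF, −78 to 0 °C; then 4, −78 to 0 °C; aq. NH4Cl
Reagents that add atoms: none
Why: γ-alkylation of a β-keto ester dianion, in which the terminal carbanion of 8 should displace the allylic bromide by SN2 much faster than it attacks or deprotonates the nitrile, joins C1 to C2 with both E alkenes intact.

Step 6
Reactants: 9 acyclic cyano keto ester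
Product: 10 bicyclic 3-oxo cyano ester
Conditions: Mn(OAc)3·2H2O (2.2 equiv), Cu(OAc)2·H2O (1.0 equiv), degassed AcOH, 25 °C
Reagents that add atoms: none
Why: Mn(OAc)3 oxidises the enol of the 2-methyl-3-oxo ester to a tertiary, electrophilic C4 radical that adds 6-endo to C5 of the (E)-C5=C10 alkene (ring A), the resulting tertiary C10 radical adds 6-endo to C9 of the (E)-C8=C9 alkene (ring B), and Cu(OAc)2 captures the tertiary C8 radical and releases the C8=C17 alkene by syn β-hydride loss from the methyl group, while Mn(OAc)3 returns monovalent copper to the divalent state. The closest known reaction type is the Mn(OAc)3/Cu(OAc)2 oxidative free-radical polyene cyclization of 2-alkylacetoacetates to trans-decalin β-keto esters, including versions steered by an 8-phenylmenthyl ester. Both rings close through chair-like 6-endo-trig transition states in a trans-anti-trans array, so anti addition across the E C5=C10 alkene sets the trans ring fusion (5α-H, 10β-CH3) and the E C8=C9 alkene places the cyanoethyl chain equatorial (β) at C9. At C4 the non-chelated radical reacts with the ester anti to the ketone oxygen, which should put the ester axial (β, cis to the C10 methyl) and the methyl equatorial, and both C2 epimers of 9 converge because the radical is planar. The absolute sense comes from the auxiliary, whose phenyl ring covers one face of the planar dicarbonyl radical so that C5 bonds to the open face, and the minor facial isomer is a diastereomer that chromatography should remove. The step needs 6-endo over 5-exo closure (secured by attack at the less substituted alkene carbon, giving a tertiary radical twice), a stop at the bicyclic stage (secured because no further alkene is present and the nitrile is a slow radical acceptor) and exocyclic olefin formation (favoured by Hofmann-type elimination from the trivalent organocopper intermediate).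

Step 7
Reactants: 10 bicyclic 3-oxo cyano ester
Product: 11 3β-hydroxy cyano ester
Conditions: NaBH4, MeOH/THF, 0 °C
Reagents that add atoms: none
Why: borohydride reduction with NaBH4 touches only the ketone, and axial hydride delivery from the α face should give the equatorial 3β-alcohol, whose configuration is irrelevant because the centre is removed in step 9.

Step 8
Reactants: 11 3β-hydroxy cyano ester
Product: 12 3β-O-(imidazol-1-ylthiocarbonyl) cyano ester
Conditions: 1,1'-thiocarbonyldiimidazole, DMAP (cat.), toluene, 80 °C
Reagents that add atoms: 1,1'-thiocarbonyldiimidazole (S=C(n1ccnc1)n1ccnc1)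
Why: acylation of the secondary alcohol under neutral conditions (no alkoxide, so no retro-aldol of the β-hydroxy ester) gives the radical-labile thiocarbonyl derivative needed for a Barton–McCombie deoxygenation.

Step 9
Reactants: 12 3β-O-(imidazol-1-ylthiocarbonyl) cyano ester
Product: 13 3-deoxy cyano ester
Conditions: Bu3SnH, AIBN (cat.), toluene, 105 °C
Reagents that add atoms: none
Why: Barton–McCombie deoxygenation, in which Bu3Sn• adds to sulfur, the C3–O bond fragments and the secondary C3 radical (no alkene within reach) is reduced by Bu3SnH, removes the oxygen that served only to activate C4.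

Step 10
Reactants: 13 3-deoxy cyano ester
Product: 15 13-oxo-15-ester (β-keto ester), via bromozinc enaminate 14 (not isolated)
Conditions: Zn (activated), BrCH2CO2Et (slow addition), THF, reflux; then 1 M aq. HCl, rt
Reagents that add atoms: ethyl bromoacetate (BrCC(=O)OCC); water (O)
Why: in the Blaise reaction the Reformatsky reagent BrZnCH2CO2Et adds to the nitrile carbon to give a chelated zinc enaminate that acid hydrolyses to the β-keto ester, adding C14 and C15 while the hindered neopentyl C19 ester is untouched.

Step 11
Reactants: 15 13-oxo-15-ester (β-keto ester)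
Product: 17 (Z)-enol phosphate, via sodium enolate 16 (not isolated)
Conditions: NaH, Et2O, 0 °C; then ClP(O)(OEt)2, 0 °C to rt
Reagents that add atoms: diethyl chlorophosphate (CCOP(=O)(Cl)OCC)
Why: O-phosphorylation of the chelated sodium enolate of a β-keto ester in ether should give the (Z)-enol phosphate (oxygen cis to the ester), fixing the geometry that step 12 transfers to the alkene.

Step 12
Reactants: 17 (Z)-enol phosphate
Product: 18 (13E)-diester
Conditions: Me2CuLi (from MeLi and CuI), Et2O, −78 to −45 °C; aq. NH4Cl
Reagents that add atoms: methyllithium (C[Li]); lithium dimethylcuprate ([Li+].C[Cu-]C)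
Why: organocuprate substitution of a β-phosphoryloxy enoate proceeds with retention of geometry, so the new methyl (C16) ends cis to the ester and the C13=C14 alkene is E.

Step 13
Reactants: 18 (13E)-diester
Product: 19 labda-8(17),13E-diene-15,19-diol
Conditions: LiAlH4, THF, 0 to 40 °C; aq. NaOH work-up
Reagents that add atoms: none
Why: hydride reduction with LiAlH4 takes the conjugated ethyl ester 1,2 to the allylic alcohol and the hindered neopentyl ester to the C19 carbinol in one operation, releasing auxiliary 5 for recovery, while isolated alkenes are inert.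

Step 14
Reactants: 19 labda-8(17),13E-diene-15,19-diol
Product: 20 19-hydroxylabda-8(17),13E-dien-15-yl acetate
Conditions: Ac2O (1.1 equiv), pyridine, CH2Cl2, −20 to 0 °C
Reagents that add atoms: acetic anhydride (CC(=O)OC(C)=O)
Why: kinetically selective acetylation, since the unhindered allylic primary C15 hydroxyl should react much faster than the neopentyl C19 hydroxyl, which is axial and 1,3-diaxial to the C10 methyl.

Step 15
Reactants: 20 19-hydroxylabda-8(17),13E-dien-15-yl acetate
Product: 21 19-oxolabda-8(17),13E-dien-15-yl acetate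
Conditions: Dess–Martin periodinane, CH2Cl2, 0 °C to rt
Reagents that add atoms: none
Why: Dess–Martin oxidation converts the hindered primary alcohol to the aldehyde under mild conditions that leave the allylic acetate and both alkenes untouched, and the quaternary α-carbon cannot epimerise.

Step 16
Reactants: 21 19-oxolabda-8(17),13E-dien-15-yl acetate
Product: 22 15-acetoxyisocupressic acid
Conditions: NaClO2, NaH2PO4, 2-methyl-2-butene, t-BuOH/H2O, rt
Reagents that add atoms: sodium chlorite ([Na+].[O-]Cl=O)
Why: Pinnick oxidation, with 2-methyl-2-butene as hypochlorite scavenger, takes the hindered aldehyde to the carboxylic acid without touching the alkenes or the acetate.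

**Compound list**

1 | geranyl bromide, (2E)-1-bromo-3,7-dimethylocta-2,6-diene | CC(C)=CCC/C(C)=C/CBr | starting material
2 | (4E)-5,9-dimethyldeca-4,8-dienenitrile | CC(C)=CCC/C(C)=C/CCC#N | intermediate
3 | (4E,8E)-10-hydroxy-5,9-dimethyldeca-4,8-dienenitrile | OC/C(C)=C/CC/C(C)=C/CCC#N | intermediate
4 | (4E,8E)-10-bromo-5,9-dimethyldeca-4,8-dienenitrile | BrC/C(C)=C/CC/C(C)=C/CCC#N | intermediate
5 | (−)-8-phenylmenthol, (1R,2S,5R)-5-methyl-2-(2-phenylpropan-2-yl)cyclohexan-1-ol | O[C@@H]1C[C@H](C)CC[C@H]1C(C)(C)c1ccccc1 | starting material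
6 | ethyl 2-methyl-3-oxobutanoate (racemic) | CCOC(=O)C(C)C(C)=O | starting material
7 | Pm 2-methyl-3-oxobutanoate (both C2 epimers) | CC(=O)C(C)C(=O)O[C@@H]1C[C@H](C)CC[C@H]1C(C)(C)c1ccccc1 | intermediate
8 | dilithium dienolate (dianion) of 7 | [Li+].[Li+].C=C([O-])C(C)=C([O-])O[C@@H]1C[C@H](C)CC[C@H]1C(C)(C)c1ccccc1 | intermediate
9 | Pm (6E,10E)-13-cyano-2,6,10-trimethyl-3-oxotrideca-6,10-dienoate (both C2 epimers) | N#CCC/C=C(\C)CC/C=C(\C)CCC(=O)C(C)C(=O)O[C@@H]1C[C@H](C)CC[C@H]1C(C)(C)c1ccccc1 | intermediate
10 | Pm 12-cyano-3-oxo-13,14,15,16-tetranorlabd-8(17)-en-19-oate (trans-decalin; 4α-CH3, 4β-CO2Pm, 5α-H, 9β-CH2CH2CN, 10β-CH3) | C=C1CC[C@@H]2[C@](C)(CCC(=O)[C@]2(C)C(=O)O[C@@H]3C[C@H](C)CC[C@H]3C(C)(C)c4ccccc4)[C@H]1CCC#N | intermediate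
11 | Pm 12-cyano-3β-hydroxy-13,14,15,16-tetranorlabd-8(17)-en-19-oate | C=C1CC[C@@H]2[C@](C)(CC[C@H](O)[C@]2(C)C(=O)O[C@@H]3C[C@H](C)CC[C@H]3C(C)(C)c4ccccc4)[C@H]1CCC#N | intermediate
12 | Pm 12-cyano-3β-(imidazol-1-ylcarbonothioyloxy)-13,14,15,16-tetranorlabd-8(17)-en-19-oate | C=C1CC[C@@H]2[C@](C)(CC[C@H](OC(=S)n5ccnc5)[C@]2(C)C(=O)O[C@@H]3C[C@H](C)CC[C@H]3C(C)(C)c4ccccc4)[C@H]1CCC#N | intermediate
13 | Pm 12-cyano-13,14,15,16-tetranorlabd-8(17)-en-19-oate | C=C1CC[C@@H]2[C@](C)(CCC[C@]2(C)C(=O)O[C@@H]3C[C@H](C)CC[C@H]3C(C)(C)c4ccccc4)[C@H]1CCC#N | intermediate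
14 | 15-ethyl 19-Pm (13Z)-13-(bromozincioamino)-16-norlabda-8(17),13-diene-15,19-dioate | C=C1CC[C@@H]2[C@](C)(CCC[C@]2(C)C(=O)O[C@@H]3C[C@H](C)CC[C@H]3C(C)(C)c4ccccc4)[C@H]1CC/C(N[Zn]Br)=C/C(=O)OCC | intermediate
15 | 15-ethyl 19-Pm 13-oxo-16-norlabd-8(17)-ene-15,19-dioate | C=C1CC[C@@H]2[C@](C)(CCC[C@]2(C)C(=O)O[C@@H]3C[C@H](C)CC[C@H]3C(C)(C)c4ccccc4)[C@H]1CCC(=O)CC(=O)OCC | intermediate
16 | sodium (13Z)-enolate of 15 | [Na+].C=C1CC[C@@H]2[C@](C)(CCC[C@]2(C)C(=O)O[C@@H]3C[C@H](C)CC[C@H]3C(C)(C)c4ccccc4)[C@H]1CC/C([O-])=C/C(=O)OCC | intermediate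
17 | 15-ethyl 19-Pm (13Z)-13-(diethoxyphosphoryloxy)-16-norlabda-8(17),13-diene-15,19-dioate | C=C1CC[C@@H]2[C@](C)(CCC[C@]2(C)C(=O)O[C@@H]3C[C@H](C)CC[C@H]3C(C)(C)c4ccccc4)[C@H]1CC/C(OP(=O)(OCC)OCC)=C/C(=O)OCC | intermediate
18 | 15-ethyl 19-Pm labda-8(17),13E-diene-15,19-dioate | C=C1CC[C@@H]2[C@](C)(CCC[C@]2(C)C(=O)O[C@@H]3C[C@H](C)CC[C@H]3C(C)(C)c4ccccc4)[C@H]1CC/C(C)=C/C(=O)OCC | intermediate
19 | labda-8(17),13E-diene-15,19-diol | C=C1CC[C@@H]2[C@](C)(CCC[C@]2(C)CO)[C@H]1CC/C(C)=C/CO | intermediate
20 | 19-hydroxylabda-8(17),13E-dien-15-yl acetate | C=C1CC[C@@H]2[C@](C)(CCC[C@]2(C)CO)[C@H]1CC/C(C)=C/COC(C)=O | intermediate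
21 | 19-oxolabda-8(17),13E-dien-15-yl acetate | C=C1CC[C@@H]2[C@](C)(CCC[C@]2(C)C=O)[C@H]1CC/C(C)=C/COC(C)=O | intermediate
22 | 15-acetoxyisocupressic acid, 15-acetoxylabda-8(17),13E-dien-19-oic acid, (1S,4aR,5S,8aR)-5-[(3E)-5-acetoxy-3-methylpent-3-enyl]-1,4a-dimethyl-6-methylidenedecahydronaphthalene-1-carboxylic acid | C=C1CC[C@@H]2[C@](C)(CCC[C@]2(C)C(=O)O)[C@H]1CC/C(C)=C/COC(C)=O | target

**Step count**

Total step count: 16. Longest linear sequence: 15 steps (steps 1–3 and 5–16); step 4 is the only off-line step.

**Three steps most likely to fail**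

Step 6. What may go wrong: oxidation of the intermediate tertiary C10 radical before ring B closes, or loss of a ring proton instead of a methyl proton at the end of the cascade. The fallback replaces the oxidative cascade by a non-oxidative phenylselanyl group-transfer cascade and sets out from 9. PhSeCl and pyridine (CH2Cl2, 0 °C) would give the 2-phenylselanyl keto ester F1. Irradiation (sunlamp, benzene, 20 °C, dilute) would generate the same C4 radical, and since no oxidant is present the C10 radical can only cyclize; phenylselanyl transfer to the C8 radical would give the bicyclic tertiary C8 selenide F2. Oxidation with H2O2 and pyridine (CH2Cl2, 0 °C) and syn elimination of the selenoxide toward the C17 methyl group would come back to the route at 10.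

Step 2. What may go wrong: oxidation at the allylic positions of the internal alkene, over-oxidation to the enal and low conversion. The fallback functionalises the terminus by cleavage and re-olefination instead of C–H oxidation and sets out from 2. NBS in aqueous THF (0 °C) would give the terminal bromohydrin F3, K2CO3 in MeOH the terminal epoxide F4, and H5IO6 (Et2O/THF, 0 °C) the trisnor aldehyde F5. A Wittig reaction with 2-(triphenylphosphoranylidene)propanal (toluene, 80 °C) would give the (E)-enal F6, and NaBH4 (MeOH, 0 °C) would come back to the route at 3.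

Step 10. What may go wrong: self-condensation of the zinc enolate, deprotonation α to the nitrile and incomplete addition. The fallback homologates an aldehyde instead of adding to the nitrile and sets out from 13. i-Bu2AlH (toluene, −78 °C; aqueous tartrate work-up) would reduce the nitrile, leaving the hindered C19 ester, to the C13 aldehyde F7. SnCl2-catalysed insertion of ethyl diazoacetate (Roskamp reaction, CH2Cl2, 20 °C) would come back to the route at 15.

**Further compounds**

F1 | step 6 | Pm (6E,10E)-13-cyano-2,6,10-trimethyl-3-oxo-2-(phenylselanyl)trideca-6,10-dienoate (both C2 epimers) | N#CCC/C=C(\C)CC/C=C(\C)CCC(=O)C(C)([Se]c1ccccc1)C(=O)O[C@@H]1C[C@H](C)CC[C@H]1C(C)(C)c1ccccc1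
F2 | step 6 | Pm 12-cyano-3-oxo-8-(phenylselanyl)-13,14,15,16-tetranorlabdan-19-oate (C8 epimers) | CC1([Se]c5ccccc5)CC[C@@H]2[C@](C)(CCC(=O)[C@]2(C)C(=O)O[C@@H]3C[C@H](C)CC[C@H]3C(C)(C)c4ccccc4)[C@H]1CCC#N
F3 | step 2 | (4E)-8-bromo-9-hydroxy-5,9-dimethyldec-4-enenitrile (racemic) | CC(C)(O)C(Br)CC/C(C)=C/CCC#N
F4 | step 2 | (4E)-7-(3,3-dimethyloxiran-2-yl)-5-methylhept-4-enenitrile (racemic) | CC1(C)OC1CC/C(C)=C/CCC#N
F5 | step 2 | (4E)-5-methyl-8-oxooct-4-enenitrile | O=CCC/C(C)=C/CCC#N
F6 | step 2 | (4E,8E)-5,9-dimethyl-10-oxodeca-4,8-dienenitrile | O=C/C(C)=C/CC/C(C)=C/CCC#N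
F7 | step 10 | Pm 13-oxo-14,15,16-trinorlabd-8(17)-en-19-oate (C13 aldehyde) | C=C1CC[C@@H]2[C@](C)(CCC[C@]2(C)C(=O)O[C@@H]3C[C@H](C)CC[C@H]3C(C)(C)c4ccccc4)[C@H]1CCC=O
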